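**Retrosynthetic overview**
- The target is unmasked from a spiro-dioxolane ketal of its C6 ketone; before that come O-methylation and 1,2-allylation of the C5 carbonyl of a masked ortho-quinone, where a chiral tert-butyl-dioxolane controls C5.
- The masked ortho-quinone comes from oxidative dearomatization of a 5-hydroxy-2,3-dihydrobenzofuran whose 6-oxygen carries a chiral 2-hydroxyalkyl tether.
- The trans-dihydrofuran ring (ring B) is closed by acid-mediated C2–O1 bond formation from a 1,2-diarylpropanol.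
- The C2–C3 bond is made by an intermolecular Evans syn-aldol between an arylacetyl oxazolidinone and 3,4,5-trimethoxybenzaldehyde; the acyl carbon is then reduced to the C3 methyl.
- The arylacetic acid is built from resorcinol by three directed ortho-metalations. Ring order: aromatic ring A first, ring B in step 14, ring A dearomatized last (steps 18–21).

Assumption: in the spiroketal of step 18 the tert-butyl group lies on the carbonyl side and the allyl Grignard reagent enters anti to it (this sense is a model, not an established fact; a fallback covers the opposite outcome); numbers are given to substrates, fragment partners, intermediates and products, while simple reagents are named with SMILES in each step.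

**Route**

Step 1
Reactants: 1 resorcinol
Product: 2 1,3-bis(methoxymethoxy)benzene
Conditions: MOMCl (2.5 equiv), iPr2NEt (3 equiv), CH2Cl2, 0 °C → rt
Reagents that add atoms: chloromethyl methyl ether, COCCl
Why: Double O-alkylation (Williamson-type acetal ether formation) installs the two MOM groups that direct all later ortho-lithiations; no stereocenter.

Step 2
Reactants: 2 1,3-bis(methoxymethoxy)benzene
Product: 5 2,6-bis(methoxymethoxy)phenol, via aryllithium 3 (not isolated), via arylboronate 4 (not isolated)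
Conditions: n-BuLi, THF, 0 °C; B(OMe)3, −78 °C → rt; aq. NaOH, 30% H2O2, 0 °C → rt
Reagents that add atoms: hydrogen peroxide, OO
Why: Directed ortho-metalation at the doubly activated position between the two OMOM groups, then borylation and oxidative C–B to C–O conversion; no stereocenter.

Step 3
Reactants: 5 2,6-bis(methoxymethoxy)phenol
Product: 6 2-methoxy-1,3-bis(methoxymethoxy)benzene
Conditions: MeI, K2CO3, acetone, reflux
Reagents that add atoms: iodomethane, CI
Why: Williamson methylation of the phenoxide fixes the future 7-methoxy group; no stereocenter.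

Step 4
Reactants: 6 2-methoxy-1,3-bis(methoxymethoxy)benzene
Product: 9 3-methoxy-2,4-bis(methoxymethoxy)phenol, via aryllithium 7 (not isolated), via arylboronate 8 (not isolated)
Conditions: n-BuLi, TMEDA, THF, −20 → 0 °C; B(OMe)3, −78 °C → rt; aq. NaOH, 30% H2O2, 0 °C → rt
Reagents that add atoms: hydrogen peroxide, OO
Why: Directed ortho-metalation next to an OMOM group (both such positions are equivalent by symmetry), then borylation and oxidation introduce the future 5-oxygen; no stereocenter.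

Step 5
Reactants: 9 3-methoxy-2,4-bis(methoxymethoxy)phenol
Product: 10 1-(benzyloxy)-3-methoxy-2,4-bis(methoxymethoxy)benzene
Conditions: BnBr, K2CO3, DMF, rt
Reagents that add atoms: benzyl bromide, BrCc1ccccc1
Why: Williamson benzylation gives the 5-oxygen a protecting group orthogonal to MOM; no stereocenter.

Step 6
Reactants: 10 1-(benzyloxy)-3-methoxy-2,4-bis(methoxymethoxy)benzene
Product: 12 2-[5-(benzyloxy)-3-methoxy-2,4-bis(methoxymethoxy)phenyl]ethan-1-ol, via aryllithium 11 (not isolated)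
Conditions: n-BuLi, TMEDA, THF, −40 → 0 °C; ethylene oxide (THF solution), 0 °C → rt; H2O
Reagents that add atoms: ethylene oxide, C1CO1
Why: Directed ortho-metalation at the only position ortho to an OMOM group (OMOM outranks OBn as a directing group), then epoxide opening by the aryllithium adds the two-carbon chain; no stereocenter.

Step 7
Reactants: 12 2-[5-(benzyloxy)-3-methoxy-2,4-bis(methoxymethoxy)phenyl]ethan-1-ol
Product: 14 2-[5-(benzyloxy)-3-methoxy-2,4-bis(methoxymethoxy)phenyl]acetic acid, via arylacetaldehyde 13 (not isolated)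
Conditions: Dess–Martin periodinane, CH2Cl2, 0 °C → rt; then NaClO2, NaH2PO4, 2-methyl-2-butene, t-BuOH–H2O, 0 °C → rt
Reagents that add atoms: sodium chlorite, [Na+].[O-]Cl=O
Why: Dess–Martin oxidation to the aldehyde and Pinnick oxidation to the acid, with 2-methyl-2-butene scavenging HOCl so the electron-rich ring is not chlorinated; no stereocenter.

Step 8
Reactants: 14 2-[5-(benzyloxy)-3-methoxy-2,4-bis(methoxymethoxy)phenyl]acetic acid; 15 (S)-4-benzyl-1,3-oxazolidin-2-one
Product: 17 (4S)-4-benzyl-3-{[5-(benzyloxy)-3-methoxy-2,4-bis(methoxymethoxy)phenyl]acetyl}-1,3-oxazolidin-2-one, via mixed pivalic anhydride 16 (not isolated)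
Conditions: PivCl, Et3N, THF, −20 °C; then LiCl, 15, rt
Reagents that add atoms: none
Why: N-acylation of the oxazolidinone through the mixed anhydride occurs at the unhindered arylacetyl carbonyl; the auxiliary brings its own S center.

Step 9 (key step)
Reactants: 17 (4S)-4-benzyl-3-{[5-(benzyloxy)-3-methoxy-2,4-bis(methoxymethoxy)phenyl]acetyl}-1,3-oxazolidin-2-one; 18 3,4,5-trimethoxybenzaldehyde
Product: 20 (4S)-4-benzyl-3-[(2S,3S)-2-[5-(benzyloxy)-3-methoxy-2,4-bis(methoxymethoxy)phenyl]-3-hydroxy-3-(3,4,5-trimethoxyphenyl)propanoyl]-1,3-oxazolidin-2-one, via boron enolate 19 (not isolated)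
Conditions: (n-Bu)2BOTf, iPr2NEt, CH2Cl2, −78 → 0 °C; 18, −78 → 0 °C; pH 7 buffer, MeOH, 30% H2O2, 0 °C
Reagents that add atoms: none
Why: Evans syn-aldol: the dibutylboron Z-enolate reacts through a closed Zimmerman–Traxler chair on the face away from the auxiliary benzyl group, which joins the two aryl fragments and sets the α-carbon (future C3) as S and the carbinol (future C2) as S.

Step 10
Reactants: 20 the syn-aldol adduct
Product: 21 (4S)-4-benzyl-3-[(2S,3S)-2-[5-(benzyloxy)-3-methoxy-2,4-bis(methoxymethoxy)phenyl]-3-[(tert-butyldimethylsilyl)oxy]-3-(3,4,5-trimethoxyphenyl)propanoyl]-1,3-oxazolidin-2-one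
Conditions: TBSOTf, 2,6-lutidine, CH2Cl2, −78 → 0 °C
Reagents that add atoms: tert-butyldimethylsilyl trifluoromethanesulfonate, CC(C)(C)[Si](C)(C)OS(=O)(=O)C(F)(F)F
Why: Silylation of the secondary alcohol blocks retro-aldol cleavage and alkoxide-driven fragmentation in the following reductions; no new stereocenter.

Step 11
Reactants: 21 the silylated imide
Product: 22 (2R,3S)-2-[5-(benzyloxy)-3-methoxy-2,4-bis(methoxymethoxy)phenyl]-3-[(tert-butyldimethylsilyl)oxy]-3-(3,4,5-trimethoxyphenyl)propan-1-ol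
Conditions: LiBH4, H2O (1.1 equiv), Et2O–THF, 0 °C
Reagents that add atoms: none
Why: Reductive cleavage of the imide by hydride attack on the exocyclic carbonyl gives the primary alcohol and frees the auxiliary without epimerising the α-center (its descriptor changes to R only through CIP priorities).

Step 12
Reactants: 22 the primary alcohol
Product: 23 (2R,3S)-2-[5-(benzyloxy)-3-methoxy-2,4-bis(methoxymethoxy)phenyl]-3-[(tert-butyldimethylsilyl)oxy]-3-(3,4,5-trimethoxyphenyl)propyl 4-methylbenzenesulfonate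
Conditions: TsCl, Et3N, 4-(dimethylamino)pyridine (cat.), CH2Cl2, 0 °C → rt
Reagents that add atoms: 4-methylbenzenesulfonyl chloride, Cc1ccc(cc1)S(=O)(=O)Cl
Why: Sulfonylation turns the primary alcohol into a leaving group; no stereocenter is touched.

Step 13
Reactants: 23 the tosylate
Product: 24 tert-butyl{[(1S,2S)-2-[5-(benzyloxy)-3-methoxy-2,4-bis(methoxymethoxy)phenyl]-1-(3,4,5-trimethoxyphenyl)propyl]oxy}dimethylsilane
Conditions: LiBHEt3, THF, 0 °C → rt
Reagents that add atoms: none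
Why: SN2 displacement of the primary tosylate by hydride converts the former acyl carbon into the C3 methyl group; stereocenters untouched.

Step 14
Reactants: 24 the silyl ether
Product: 26 (2S,3S)-5-(benzyloxy)-7-methoxy-3-methyl-2-(3,4,5-trimethoxyphenyl)-2,3-dihydro-1-benzofuran-6-ol (2,3-trans), via triol 25 (not isolated)
Conditions: HCl (3 M in MeOH), THF, 40 °C; evaporate; CF3CO2H (2 equiv), CH2Cl2 (0.01 M), 0 °C
Reagents that add atoms: none
Why: Acidic methanolysis removes both MOM ethers and the silyl ether, and the benzylic cation at C2 (SN1) is captured by the neighbouring phenol oxygen to close the five-membered ring with the aryl group trans to the C3 methyl (kinetic and thermodynamic preference), so C2 ends as S while C3 is untouched.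

Step 15
Reactants: 26 the dihydrobenzofuran-6-ol; 27 1-bromo-3,3-dimethylbutan-2-one
Product: 28 1-{[(2S,3S)-5-(benzyloxy)-7-methoxy-3-methyl-2-(3,4,5-trimethoxyphenyl)-2,3-dihydro-1-benzofuran-6-yl]oxy}-3,3-dimethylbutan-2-one
Conditions: K2CO3, acetone, 50 °C
Reagents that add atoms: none
Why: Williamson etherification of the hindered 6-phenoxide with a very reactive α-bromoketone installs the tether; no stereocenter.

Step 16
Reactants: 28 the aryloxy ketone
Product: 29 (2R)-1-{[(2S,3S)-5-(benzyloxy)-7-methoxy-3-methyl-2-(3,4,5-trimethoxyphenyl)-2,3-dihydro-1-benzofuran-6-yl]oxy}-3,3-dimethylbutan-2-ol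
Conditions: (R)-Me-CBS [(R)-1-methyl-3,3-diphenyltetrahydro-1H,3H-pyrrolo[1,2-c][1,3,2]oxazaborole] (0.2 equiv), BH3·SMe2, THF, −20 °C; MeOH
Reagents that add atoms: none
Why: Corey–Bakshi–Shibata reduction: the catalyst distinguishes tert-butyl (large) from CH2OAr (small) and delivers hydride to one face, setting the tether carbinol as R.

Step 17
Reactants: 29 the benzyl ether
Product: 30 (2S,3S)-6-{[(2R)-2-hydroxy-3,3-dimethylbutyl]oxy}-7-methoxy-3-methyl-2-(3,4,5-trimethoxyphenyl)-2,3-dihydro-1-benzofuran-5-ol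
Conditions: H2 (1 atm), Pd/C, EtOAc, rt
Reagents that add atoms: none
Why: Hydrogenolysis of the benzyl ether frees the 5-phenol, and the run is stopped at full conversion because the cyclic benzylic aryl ether at C2 cleaves much more slowly; no stereocenter changes.

Step 18
Reactants: 30 the 5-phenol
Product: 31 (2S,3S,6S,4'R)-4'-tert-butyl-7-methoxy-3-methyl-2-(3,4,5-trimethoxyphenyl)-2,3-dihydro-5H-spiro[1-benzofuran-6,2'-[1,3]dioxolan]-5-one (dioxolane oxygen bearing the CH(t-Bu) carbon on the face of the C3 methyl)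
Conditions: PhI(OAc)2, CF3CH2OH, −40 °C
Reagents that add atoms: none
Why: Oxidative dearomatizing spiroketalization: the iodine reagent activates the phenol oxygen and the tether hydroxyl attacks the ipso carbon C6 in a five-membered ring closure, with the tether center setting the spiro center (tert-butyl toward the carbonyl side, away from the C7 methoxy); this center is only a relay and is removed in step 21.

Step 19
Reactants: 31 the spiroketal dienone
Product: 32 (2S,3S,5R,6R,4'R)-4'-tert-butyl-7-methoxy-3-methyl-5-(prop-2-en-1-yl)-2-(3,4,5-trimethoxyphenyl)-2,3-dihydro-5H-spiro[1-benzofuran-6,2'-[1,3]dioxolan]-5-ol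
Conditions: CH2=CHCH2MgBr, THF, −78 °C; pH 7 buffer
Reagents that add atoms: allylmagnesium bromide, C=CC[Mg]Br
Why: Carbonyl allylation (Grignard 1,2-addition) at C5: the tert-butyl group of the dioxolane shields one face, so the allyl group enters from the face of the C2 aryl group and sets C5 as R, and any C5 epimer is removed by chromatography because the tether centers are close by.

Step 20
Reactants: 32 the tertiary alcohol
Product: 33 (2S,3S,5R,6R,4'R)-4'-tert-butyl-5,7-dimethoxy-3-methyl-5-(prop-2-en-1-yl)-2-(3,4,5-trimethoxyphenyl)-2,3-dihydro-5H-spiro[1-benzofuran-6,2'-[1,3]dioxolane]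
Conditions: MeI (10 equiv), NaH, THF–DMF, 0 °C
Reagents that add atoms: iodomethane, CI
Why: Williamson methylation of the tertiary alkoxide with MeI present from the start; the sodium counter-ion and 0 °C keep the anionic oxy-Cope shift of this 1,5-dien-3-olate out of play, and C5 is untouched.

Step 21
Reactants: 33 the methyl ether
Product: 34 (2S,3S,5R)-5,7-dimethoxy-3-methyl-5-(prop-2-en-1-yl)-2-(3,4,5-trimethoxyphenyl)-2,3-dihydro-1-benzofuran-6(5H)-one (target)
Conditions: 0.1 M aq. HCl, THF, 0 °C; NaHCO3; work-up below 30 °C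
Reagents that add atoms: water, O
Why: Acid-catalysed ketal hydrolysis: ionisation at C6 gives a cation stabilised by the ring oxygen through the C7=C7a double bond (vinylogous ester), so it proceeds under conditions too mild for allyl migration; the spiro center vanishes and C2, C3 and C5 are untouched.

**Compound list**

1 | resorcinol | Oc1cccc(O)c1 | starting material
2 | 1,3-bis(methoxymethoxy)benzene | COCOc1cccc(OCOC)c1 | intermediate
3 | [2,6-bis(methoxymethoxy)phenyl]lithium | [Li]c1c(OCOC)cccc1OCOC | intermediate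
4 | dimethyl [2,6-bis(methoxymethoxy)phenyl]boronate | COB(OC)c1c(OCOC)cccc1OCOC | intermediate
5 | 2,6-bis(methoxymethoxy)phenol | Oc1c(OCOC)cccc1OCOC | intermediate
6 | 2-methoxy-1,3-bis(methoxymethoxy)benzene | COCOc1cccc(OCOC)c1OC | intermediate
7 | [3-methoxy-2,4-bis(methoxymethoxy)phenyl]lithium | [Li]c1ccc(OCOC)c(OC)c1OCOC | intermediate
8 | dimethyl [3-methoxy-2,4-bis(methoxymethoxy)phenyl]boronate | COB(OC)c1ccc(OCOC)c(OC)c1OCOC | intermediate
9 | 3-methoxy-2,4-bis(methoxymethoxy)phenol | Oc1ccc(OCOC)c(OC)c1OCOC | intermediate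
10 | 1-(benzyloxy)-3-methoxy-2,4-bis(methoxymethoxy)benzene | COCOc1ccc(OCc2ccccc2)c(OCOC)c1OC | intermediate
11 | [5-(benzyloxy)-3-methoxy-2,4-bis(methoxymethoxy)phenyl]lithium | [Li]c1cc(OCc2ccccc2)c(OCOC)c(OC)c1OCOC | intermediate
12 | 2-[5-(benzyloxy)-3-methoxy-2,4-bis(methoxymethoxy)phenyl]ethan-1-ol | OCCc1cc(OCc2ccccc2)c(OCOC)c(OC)c1OCOC | intermediate
13 | 2-[5-(benzyloxy)-3-methoxy-2,4-bis(methoxymethoxy)phenyl]acetaldehyde | O=CCc1cc(OCc2ccccc2)c(OCOC)c(OC)c1OCOC | intermediate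
14 | 2-[5-(benzyloxy)-3-methoxy-2,4-bis(methoxymethoxy)phenyl]acetic acid | OC(=O)Cc1cc(OCc2ccccc2)c(OCOC)c(OC)c1OCOC | intermediate
15 | (S)-4-benzyl-1,3-oxazolidin-2-one | O=C1N[C@@H](Cc2ccccc2)CO1 | starting material
16 | mixed anhydride of 14 with pivalic acid | CC(C)(C)C(=O)OC(=O)Cc1cc(OCc2ccccc2)c(OCOC)c(OC)c1OCOC | intermediate
17 | (4S)-4-benzyl-3-{[5-(benzyloxy)-3-methoxy-2,4-bis(methoxymethoxy)phenyl]acetyl}-1,3-oxazolidin-2-one | O=C1OC[C@H](Cc2ccccc2)N1C(=O)Cc3cc(OCc4ccccc4)c(OCOC)c(OC)c3OCOC | intermediate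
18 | 3,4,5-trimethoxybenzaldehyde | COc1cc(C=O)cc(OC)c1OC | starting material
19 | dibutylboron (Z)-enolate of 17 | CCCCB(CCCC)O/C(=C\c1cc(OCc2ccccc2)c(OCOC)c(OC)c1OCOC)N1[C@@H](Cc2ccccc2)COC1=O | intermediate
20 | (4S)-4-benzyl-3-[(2S,3S)-2-aryl-3-hydroxy-3-(3,4,5-trimethoxyphenyl)propanoyl]-1,3-oxazolidin-2-one (aryl = 5-benzyloxy-3-methoxy-2,4-bis(methoxymethoxy)phenyl) | O=C1OC[C@H](Cc2ccccc2)N1C(=O)[C@@H](c3cc(OCc4ccccc4)c(OCOC)c(OC)c3OCOC)[C@H](O)c5cc(OC)c(OC)c(OC)c5 | intermediate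
21 | tert-butyldimethylsilyl ether of 20 (2S,3S) | O=C1OC[C@H](Cc2ccccc2)N1C(=O)[C@@H](c3cc(OCc4ccccc4)c(OCOC)c(OC)c3OCOC)[C@H](O[Si](C)(C)C(C)(C)C)c5cc(OC)c(OC)c(OC)c5 | intermediate
22 | (2R,3S)-2-[5-(benzyloxy)-3-methoxy-2,4-bis(methoxymethoxy)phenyl]-3-[(tert-butyldimethylsilyl)oxy]-3-(3,4,5-trimethoxyphenyl)propan-1-ol | OC[C@@H](c1cc(OCc2ccccc2)c(OCOC)c(OC)c1OCOC)[C@H](O[Si](C)(C)C(C)(C)C)c3cc(OC)c(OC)c(OC)c3 | intermediate
23 | 4-methylbenzenesulfonate of 22 (2R,3S) | Cc1ccc(cc1)S(=O)(=O)OC[C@@H](c2cc(OCc3ccccc3)c(OCOC)c(OC)c2OCOC)[C@H](O[Si](C)(C)C(C)(C)C)c4cc(OC)c(OC)c(OC)c4 | intermediate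
24 | tert-butyl{[(1S,2S)-2-[5-(benzyloxy)-3-methoxy-2,4-bis(methoxymethoxy)phenyl]-1-(3,4,5-trimethoxyphenyl)propyl]oxy}dimethylsilane | C[C@@H](c1cc(OCc2ccccc2)c(OCOC)c(OC)c1OCOC)[C@H](O[Si](C)(C)C(C)(C)C)c3cc(OC)c(OC)c(OC)c3 | intermediate
25 | 4-(benzyloxy)-6-[(1S,2S)-1-hydroxy-1-(3,4,5-trimethoxyphenyl)propan-2-yl]-2-methoxybenzene-1,3-diol | C[C@@H](c1cc(OCc2ccccc2)c(O)c(OC)c1O)[C@H](O)c3cc(OC)c(OC)c(OC)c3 | intermediate
26 | (2S,3S)-5-(benzyloxy)-7-methoxy-3-methyl-2-(3,4,5-trimethoxyphenyl)-2,3-dihydro-1-benzofuran-6-ol | COc1c(O)c(OCc2ccccc2)cc3c1O[C@H](c1cc(OC)c(OC)c(OC)c1)[C@H]3C | intermediate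
27 | 1-bromo-3,3-dimethylbutan-2-one | CC(C)(C)C(=O)CBr | starting material
28 | 1-{[(2S,3S)-5-(benzyloxy)-7-methoxy-3-methyl-2-(3,4,5-trimethoxyphenyl)-2,3-dihydro-1-benzofuran-6-yl]oxy}-3,3-dimethylbutan-2-one | COc1c(OCC(=O)C(C)(C)C)c(OCc2ccccc2)cc3c1O[C@H](c1cc(OC)c(OC)c(OC)c1)[C@H]3C | intermediate
29 | (2R)-1-{[(2S,3S)-5-(benzyloxy)-7-methoxy-3-methyl-2-(3,4,5-trimethoxyphenyl)-2,3-dihydro-1-benzofuran-6-yl]oxy}-3,3-dimethylbutan-2-ol | COc1c(OC[C@H](O)C(C)(C)C)c(OCc2ccccc2)cc3c1O[C@H](c1cc(OC)c(OC)c(OC)c1)[C@H]3C | intermediate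
30 | (2S,3S)-6-{[(2R)-2-hydroxy-3,3-dimethylbutyl]oxy}-7-methoxy-3-methyl-2-(3,4,5-trimethoxyphenyl)-2,3-dihydro-1-benzofuran-5-ol | COc1c(OC[C@H](O)C(C)(C)C)c(O)cc2c1O[C@H](c1cc(OC)c(OC)c(OC)c1)[C@H]2C | intermediate
31 | (2S,3S,6S,4'R)-4'-tert-butyl-7-methoxy-3-methyl-2-(3,4,5-trimethoxyphenyl)-2,3-dihydro-5H-spiro[1-benzofuran-6,2'-[1,3]dioxolan]-5-one | COC1=C2O[C@H](c3cc(OC)c(OC)c(OC)c3)[C@@H](C)C2=CC(=O)[C@]14OC[C@@H](C(C)(C)C)O4 | intermediate
32 | (2S,3S,5R,6R,4'R)-4'-tert-butyl-7-methoxy-3-methyl-5-(prop-2-en-1-yl)-2-(3,4,5-trimethoxyphenyl)-2,3-dihydro-5H-spiro[1-benzofuran-6,2'-[1,3]dioxolan]-5-ol | COC1=C2O[C@H](c3cc(OC)c(OC)c(OC)c3)[C@@H](C)C2=C[C@](O)(CC=C)[C@]14OC[C@@H](C(C)(C)C)O4 | intermediate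
33 | (2S,3S,5R,6R,4'R)-4'-tert-butyl-5,7-dimethoxy-3-methyl-5-(prop-2-en-1-yl)-2-(3,4,5-trimethoxyphenyl)-2,3-dihydro-5H-spiro[1-benzofuran-6,2'-[1,3]dioxolane] | COC1=C2O[C@H](c3cc(OC)c(OC)c(OC)c3)[C@@H](C)C2=C[C@](OC)(CC=C)[C@]14OC[C@@H](C(C)(C)C)O4 | intermediate
34 | (2S,3S,5R)-5,7-dimethoxy-3-methyl-5-(prop-2-en-1-yl)-2-(3,4,5-trimethoxyphenyl)-2,3-dihydro-1-benzofuran-6(5H)-one | C=CC[C@@]1(OC)C=C2C(=C(OC)C1=O)O[C@H](c1cc(OC)c(OC)c(OC)c1)[C@H]2C | target

**Step count and risks**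

Total step count: 21. Longest linear sequence: 21 steps (1 → 34); 15, 18 and 27 are bought.

Steps most likely to fail:

Step 11 (reductive removal of the auxiliary from the crowded imide 21; attack on the ring carbonyl of the oxazolidinone can compete). Fallback: set out from 21 and hydrolyse the imide with LiOH/H2O2 (THF–H2O, 0 °C), which cleaves only the exocyclic acyl group and gives the carboxylic acid F1. Reduction of F1 with BH3·SMe2 (THF, 0 °C → rt) gives the primary alcohol 22, where the route is rejoined.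

Step 18 (oxidative spiroketalization of the very electron-rich phenol 30; over-oxidation toward a para-quinone or a poor spiro ratio are the risks). Fallback: set out from 26 and drop the tether. Hydrogenolysis (H2, Pd/C, EtOAc) gives the catechol F2, and Ag2O (Et2O, Na2SO4, 0 °C) gives the ortho-quinone F3. Barbier allylation (allyl bromide, In powder, NaI, DMF, 0 °C) adds to the more electrophilic C5 carbonyl (C6 is a vinylogous ester) and gives both C5 epimers of the ortho-quinol, from which the (5R)-ortho-quinol F4 is separated by preparative HPLC. O-Methylation (MeI, Ag2O, CH2Cl2, dark, rt) returns to the route at 34. This path gives up control of C5 for a shorter end game.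

Step 19 (face selectivity of the allyl addition; the addition itself is dependable, the sense and level of induction are not proven for this substrate). Low selectivity is handled by chromatography of 32. If the major adduct is the 5S epimer, fallback: set out from 28 and build the mirror-image tether. Reduction with (S)-Me-CBS/BH3·SMe2 gives the (S)-alcohol F5, hydrogenolysis (H2, Pd/C) gives the phenol F6, and PhI(OAc)2 (CF3CH2OH, −40 °C) gives the spiroketal F7 with the mirror-image dioxolane. CH2=CHCH2MgBr then adds from the opposite face to give the tertiary alcohol F8 with C5 as R, NaH/MeI gives the methyl ether F9, and 0.1 M aq. HCl in THF at 0 °C returns to the route at 34.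

**Further compounds**

F1 | step 11 | (2S,3S)-2-[5-(benzyloxy)-3-methoxy-2,4-bis(methoxymethoxy)phenyl]-3-[(tert-butyldimethylsilyl)oxy]-3-(3,4,5-trimethoxyphenyl)propanoic acid | OC(=O)[C@@H](c1cc(OCc2ccccc2)c(OCOC)c(OC)c1OCOC)[C@H](O[Si](C)(C)C(C)(C)C)c3cc(OC)c(OC)c(OC)c3
F2 | step 18 | (2S,3S)-7-methoxy-3-methyl-2-(3,4,5-trimethoxyphenyl)-2,3-dihydro-1-benzofuran-5,6-diol | COc1c(O)c(O)cc2c1O[C@H](c1cc(OC)c(OC)c(OC)c1)[C@H]2C
F3 | step 18 | (2S,3S)-7-methoxy-3-methyl-2-(3,4,5-trimethoxyphenyl)-2,3-dihydro-1-benzofuran-5,6-dione | COC1=C2O[C@H](c3cc(OC)c(OC)c(OC)c3)[C@@H](C)C2=CC(=O)C1=O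
F4 | step 18 | (2S,3S,5R)-5-hydroxy-7-methoxy-3-methyl-5-(prop-2-en-1-yl)-2-(3,4,5-trimethoxyphenyl)-2,3-dihydro-1-benzofuran-6(5H)-one | COC1=C2O[C@H](c3cc(OC)c(OC)c(OC)c3)[C@@H](C)C2=C[C@](O)(CC=C)C1=O
F5 | step 19 | (2S)-1-{[(2S,3S)-5-(benzyloxy)-7-methoxy-3-methyl-2-(3,4,5-trimethoxyphenyl)-2,3-dihydro-1-benzofuran-6-yl]oxy}-3,3-dimethylbutan-2-ol | COc1c(OC[C@@H](O)C(C)(C)C)c(OCc2ccccc2)cc3c1O[C@H](c1cc(OC)c(OC)c(OC)c1)[C@H]3C
F6 | step 19 | (2S,3S)-6-{[(2S)-2-hydroxy-3,3-dimethylbutyl]oxy}-7-methoxy-3-methyl-2-(3,4,5-trimethoxyphenyl)-2,3-dihydro-1-benzofuran-5-ol | COc1c(OC[C@@H](O)C(C)(C)C)c(O)cc2c1O[C@H](c1cc(OC)c(OC)c(OC)c1)[C@H]2C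
F7 | step 19 | (2S,3S,6R,4'S)-4'-tert-butyl-7-methoxy-3-methyl-2-(3,4,5-trimethoxyphenyl)-2,3-dihydro-5H-spiro[1-benzofuran-6,2'-[1,3]dioxolan]-5-one | COC1=C2O[C@H](c3cc(OC)c(OC)c(OC)c3)[C@@H](C)C2=CC(=O)[C@@]14OC[C@H](C(C)(C)C)O4
F8 | step 19 | (2S,3S,5R,6S,4'S)-4'-tert-butyl-7-methoxy-3-methyl-5-(prop-2-en-1-yl)-2-(3,4,5-trimethoxyphenyl)-2,3-dihydro-5H-spiro[1-benzofuran-6,2'-[1,3]dioxolan]-5-ol | COC1=C2O[C@H](c3cc(OC)c(OC)c(OC)c3)[C@@H](C)C2=C[C@](O)(CC=C)[C@@]14OC[C@H](C(C)(C)C)O4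
F9 | step 19 | (2S,3S,5R,6S,4'S)-4'-tert-butyl-5,7-dimethoxy-3-methyl-5-(prop-2-en-1-yl)-2-(3,4,5-trimethoxyphenyl)-2,3-dihydro-5H-spiro[1-benzofuran-6,2'-[1,3]dioxolane] | COC1=C2O[C@H](c3cc(OC)c(OC)c(OC)c3)[C@@H](C)C2=C[C@](OC)(CC=C)[C@@]14OC[C@H](C(C)(C)C)O4
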